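## Retrosynthetic overview

1. Target 25 ⇐ diol 23 by late C6–O methacrylation ⇐ acetonide 22.
2. 22 ⇐ bromo aldehyde 20: the C7–C8 bond is made by a chromium-electrocatalytic intramolecular allylation that closes the ten-membered carbocycle; the cis α-methylene lactone forms last, by lactonisation in the same pot.
3. 20 ⇐ furanone 15: the C7 arm comes from Morita–Baylis–Hillman reaction and allylic bromination; the C8 aldehyde is carried as a dimethyl acetal.
4. 15 ⇐ enyne 12 + dioxolanone 7: acetylide acylation (C1–C2) followed by 5-endo-dig O-cyclisation gives the furanone, the first ring formed.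
5. 12 ⇐ 2,3-O-isopropylidene-D-erythronolactone (C5, C6 bought); 7 ⇐ (S)-lactic acid by self-regeneration of the stereocentre (C10); C7 and C8 are set in the macrocyclisation.

Assumption: locants used here are C1 furanone C=O, C2 furanone CH, C3 furanone O–C=, C4 C(=C15H2), C5 CHOH, C6 CH–O-methacryloyl, C7 lactone CH, C8 lactone CH–O, C9 CH2, C10 C(CH3)–O, C11/C12/C13 lactone α-C/C=O/exo-CH2; in these locants the target is (5S,6R,7S,8S,10R).

## Route

Step 1
Reactants: 1 (S)-lactic acid; 2 pivalaldehyde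
Product: 3 (2S,5S)-2-tert-butyl-5-methyl-1,3-dioxolan-4-one
Conditions: p-TsOH·H2O (cat.), H2SO4 (cat.), pentane, reflux, Dean–Stark; recrystallise from pentane/Et2O at −78 °C
Reagents that add atoms: none
Why: Acid-catalysed acetalisation (Seebach dioxolanone formation) gives the cis acetal as the thermodynamic product, its new acetal centre being set by the lactic acid centre and upgraded by crystallisation.

Step 2
Reactants: 3 (2S,5S)-2-tert-butyl-5-methyl-1,3-dioxolan-4-one; 4 allyl bromide
Product: 5 (2S,5R)-5-allyl-2-tert-butyl-5-methyl-1,3-dioxolan-4-one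
Conditions: LiN(i-Pr)2 (1.05 equiv, commercial solution), THF, −78 °C; then 4, −78 → −30 °C
Reagents that add atoms: none
Why: Seebach self-regeneration of the stereocentre: the enolate is alkylated anti to the tert-butyl group, so the quaternary centre (future C10) is formed with the required R configuration at typically ≥95:5 dr.

Step 3
Reactants: 5 (2S,5R)-5-allyl-2-tert-butyl-5-methyl-1,3-dioxolan-4-one
Product: 7 (2S,5R)-2-tert-butyl-5-(2,2-dimethoxyethyl)-5-methyl-1,3-dioxolan-4-one, via aldehyde 6 (not isolated)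
Conditions: O3, CH2Cl2/MeOH (4:1), −78 °C; Me2S, −78 °C → rt; then p-TsOH·H2O (10 mol%), rt, 3 h; NaHCO3
Reagents that add atoms: ozone, [O-][O+]=O (oxygen of 6); methanol, CO
Why: Ozonolysis with reductive work-up and in situ acid-catalysed acetalisation masks the future C8 aldehyde while the hindered tert-butyl dioxolanone survives catalytic acid at room temperature; no stereocentre is touched.

Step 4
Reactants: 8 2,3-O-isopropylidene-D-erythronolactone; 9 trimethylsilylacetylene
Product: 10 (3aR,6aR)-2,2-dimethyl-4-[(trimethylsilyl)ethynyl]tetrahydrofuro[3,4-d][1,3]dioxol-4-ol (anomer mixture)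
Conditions: 9, n-BuLi, THF, −78 °C, 30 min; then 8, −78 °C, 1 h; sat. NH4Cl
Reagents that add atoms: none
Why: Acetylide addition to a γ-lactone stops at the five-membered lactol because the tetrahedral alkoxide is stable at −78 °C; the bought C5 and C6 centres are untouched.

Step 5
Reactants: 10 (3aR,6aR)-2,2-dimethyl-4-[(trimethylsilyl)ethynyl]tetrahydrofuro[3,4-d][1,3]dioxol-4-ol
Product: 12 [(4R,5S)-5-(but-1-en-3-yn-2-yl)-2,2-dimethyl-1,3-dioxolan-4-yl]methanol, via silylated enyne alcohol 11 (not isolated)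
Conditions: Ph3PCH3Br (3.0 equiv), KN(SiMe3)2 (2.9 equiv), THF, 0 °C; 10, −78 → 0 °C; then MeOH, K2CO3 (0.3 equiv), rt
Reagents that add atoms: methyltriphenylphosphonium bromide, C[P+](c1ccccc1)(c1ccccc1)c1ccccc1.[Br-]
Why: Wittig methylenation of the ring-opened ynone tautomer installs C15 and frees the C7 hydroxyl, and methanolic carbonate then removes the alkynyl silyl group; the lithium-free ylide at low temperature is chosen to avoid epimerisation at C5.

Step 6
Reactants: 12 [(4R,5S)-5-(but-1-en-3-yn-2-yl)-2,2-dimethyl-1,3-dioxolan-4-yl]methanol; 7 (2S,5R)-2-tert-butyl-5-(2,2-dimethoxyethyl)-5-methyl-1,3-dioxolan-4-one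
Product: 15 (2R)-2-(2,2-dimethoxyethyl)-5-{1-[(4S,5R)-2,2-dimethyl-5-{[(triethylsilyl)oxy]methyl}-1,3-dioxolan-4-yl]ethenyl}-2-methylfuran-3(2H)-one, via triethylsilyl ether 13 (not isolated), via hydroxy ynone 14 (not isolated)
Conditions: 12, n-BuLi (1.0 equiv), THF, −78 °C; Et3SiCl (1.0 equiv), → 0 °C, 30 min; n-BuLi (1.05 equiv), −78 °C; 7 (1.1 equiv), −78 °C, 1 h; t-BuOH (5 equiv), −78 → 0 °C, 2 h; sat. NH4Cl
Reagents that add atoms: chlorotriethylsilane, CC[Si](CC)(CC)Cl
Why: After in situ O-silylation (which blocks a competing 6-exo-dig closure by the C7 oxygen), the lithium acetylide acylates at the dioxolanone carbonyl, whose five-membered tetrahedral adduct should hold at −78 °C and then collapse on warming with loss of pivalaldehyde to the tertiary alkoxide, which closes by 5-endo-dig oxa-Michael addition with t-BuOH as proton source; C10 is carried over unchanged.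

Step 7
Reactants: 15 (2R)-2-(2,2-dimethoxyethyl)-5-{1-[(4S,5R)-2,2-dimethyl-5-{[(triethylsilyl)oxy]methyl}-1,3-dioxolan-4-yl]ethenyl}-2-methylfuran-3(2H)-one
Product: 16 (4S,5S)-5-{1-[(5R)-5-(2,2-dimethoxyethyl)-5-methyl-4-oxo-4,5-dihydrofuran-2-yl]ethenyl}-2,2-dimethyl-1,3-dioxolane-4-carbaldehyde
Conditions: (COCl)2 (4 equiv), DMSO (8 equiv), CH2Cl2, −78 → −40 °C, 45 min; Et3N (10 equiv), −78 → 0 °C; used crude
Reagents that add atoms: none
Why: Under Swern conditions a primary triethylsilyl ether is oxidised directly to the aldehyde (silyl transfer to chloride, then normal alkoxysulfonium collapse), which saves a deprotection step; the aldehyde is used at once so C6 does not epimerise.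

Step 8
Reactants: 16 (4S,5S)-5-{1-[(5R)-5-(2,2-dimethoxyethyl)-5-methyl-4-oxo-4,5-dihydrofuran-2-yl]ethenyl}-2,2-dimethyl-1,3-dioxolane-4-carbaldehyde; 17 methyl acrylate
Product: 18 methyl 2-{hydroxy[(4R,5S)-5-{1-[(5R)-5-(2,2-dimethoxyethyl)-5-methyl-4-oxo-4,5-dihydrofuran-2-yl]ethenyl}-2,2-dimethyl-1,3-dioxolan-4-yl]methyl}prop-2-enoate (carbinol epimers)
Conditions: 17 (10 equiv), DABCO (1.0 equiv), 1,4-dioxane/H2O (1:1), rt, 24–48 h
Reagents that add atoms: none
Why: Morita–Baylis–Hillman reaction of an activated α-alkoxy aldehyde with excess acrylate; the new carbinol centre is formed as a mixture but is erased in step 9, and the base-sensitive C8 aldehyde is still masked.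

Step 9
Reactants: 18 methyl 2-{hydroxy[(4R,5S)-5-{1-[(5R)-5-(2,2-dimethoxyethyl)-5-methyl-4-oxo-4,5-dihydrofuran-2-yl]ethenyl}-2,2-dimethyl-1,3-dioxolan-4-yl]methyl}prop-2-enoate
Product: 19 methyl (2Z)-2-(bromomethyl)-3-[(4R,5S)-5-{1-[(5R)-5-(2,2-dimethoxyethyl)-5-methyl-4-oxo-4,5-dihydrofuran-2-yl]ethenyl}-2,2-dimethyl-1,3-dioxolan-4-yl]prop-2-enoate
Conditions: NBS (1.5 equiv), Me2S (1.8 equiv), CH2Cl2, 0 °C, 15 min; then 18, 0 °C → rt, 3 h
Reagents that add atoms: N-bromosuccinimide, O=C1CCC(=O)N1Br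
Why: Corey–Kim-type activation of the allylic alcohol and SN2' delivery of bromide give the thermodynamically favoured (Z)-2-(bromomethyl)enoate (C6 cis to CH2Br) under acid-free conditions that spare the acetal and acetonide.

Step 10
Reactants: 19 methyl (2Z)-2-(bromomethyl)-3-[(4R,5S)-5-{1-[(5R)-5-(2,2-dimethoxyethyl)-5-methyl-4-oxo-4,5-dihydrofuran-2-yl]ethenyl}-2,2-dimethyl-1,3-dioxolan-4-yl]prop-2-enoate
Product: 20 methyl (2Z)-2-(bromomethyl)-3-[(4R,5S)-2,2-dimethyl-5-{1-[(5R)-5-methyl-4-oxo-5-(2-oxoethyl)-4,5-dihydrofuran-2-yl]ethenyl}-1,3-dioxolan-4-yl]prop-2-enoate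
Conditions: Amberlyst-15, acetone/H2O (20:1), rt, 2–4 h; filter; used at once
Reagents that add atoms: water, O
Why: Acetal hydrolysis: the acyclic dimethyl acetal cleaves far faster than the dioxolane, acetone as solvent restores any acetonide lost, and the β-oxygenated aldehyde is released only now and without base because base would eliminate the furanone oxygen.

Step 11
Reactants: 20 methyl (2Z)-2-(bromomethyl)-3-[(4R,5S)-2,2-dimethyl-5-{1-[(5R)-5-methyl-4-oxo-5-(2-oxoethyl)-4,5-dihydrofuran-2-yl]ethenyl}-1,3-dioxolan-4-yl]prop-2-enoate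
Product: 22 5,6-O-isopropylidene acetal of the 6-O-demethacryloyl target (macrocyclic cis-fused α-methylene lactone), via silyl ether ester 21 (not isolated)
Conditions: CrCl2 (20 mol%), Me3SiCl (2.0 equiv), n-Bu4NBr (0.1 M), DMF, undivided cell, aluminium anode, nickel-foam cathode, constant current 3 mA (2.2–2.5 F/mol), 20 added by syringe pump over 10 h (final 2 mM), rt; then 1 M aq. citric acid/THF, rt, 1 h
Reagents that add atoms: none
Why: Proposed new method: a chromium-electrocatalytic intramolecular Nozaki–Hiyama allylation/lactonisation in which cathodically regenerated divalent chromium converts the allylic bromide into a 2-(methoxycarbonyl)allyl trivalent-chromium species that adds through C7 to the tethered aldehyde in a chair-like six-membered transition state, Me3SiCl takes the alkoxide off chromium so that CrCl2 turns over while the aluminium anode is consumed, and the cis-γ-silyloxy ester lactonises on acidic work-up; the (Z) geometry gives the syn adduct and hence the cis-fused lactone, allylic 1,3-strain puts H6 in the alkene plane so the aldehyde, delivered from the C5 side of the cis-dioxolane turn, bonds to C7 anti to the C6–O bond (7S, then 8S), and slow addition keeps the bromide dilute; the closest known reactions are the stoichiometric CrCl2-mediated allylative macrocyclisations to germacranolide and cembranolide lactones and the electroreductive chromium-catalysed intermolecular coupling of organic halides with aldehydes.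

Step 12
Reactants: 22 5,6-O-isopropylidene acetal of the 6-O-demethacryloyl target
Product: 23 6-O-demethacryloyl target (5,6-diol with all stereocentres arranged as in 25)
Conditions: CF3CO2H/H2O/CH2Cl2 (4:1:5), 0 °C, 30 min; toluene azeotrope
Reagents that add atoms: none
Why: Acid hydrolysis of the isopropylidene acetal; the furanone, the α-methylene lactone and the exocyclic alkene tolerate brief cold aqueous acid and no stereocentre is involved.

Step 13
Reactants: 23 6-O-demethacryloyl target (5,6-diol); 24 methacrylic anhydride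
Product: 25 CNP0142847.2 (5S,6R,7S,8S,10R)
Conditions: 24 (1.05 equiv), Et3N (2 equiv), DMAP (5 mol%), CH2Cl2, −40 → −20 °C
Reagents that add atoms: none
Why: DMAP-catalysed acylation with one equivalent of anhydride is expected to go to C6–OH, an ordinary secondary carbinol, in preference to C5–OH, which is allylic to the electron-poor dienone and shielded by the C15 methylene and the furanone; this preference is a prediction, and cold, short conditions limit 1,2-acyl migration.

## Compound list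

1 | (S)-lactic acid | C[C@H](O)C(=O)O | starting material
2 | pivalaldehyde | CC(C)(C)C=O | starting material
3 | (2S,5S)-2-tert-butyl-5-methyl-1,3-dioxolan-4-one | C[C@@H]1O[C@H](C(C)(C)C)OC1=O | intermediate
4 | allyl bromide | C=CCBr | starting material
5 | (2S,5R)-5-allyl-2-tert-butyl-5-methyl-1,3-dioxolan-4-one | C[C@]1(CC=C)O[C@H](C(C)(C)C)OC1=O | intermediate
6 | 2-[(2S,4R)-2-tert-butyl-4-methyl-5-oxo-1,3-dioxolan-4-yl]acetaldehyde | C[C@]1(CC=O)O[C@H](C(C)(C)C)OC1=O | intermediate
7 | (2S,5R)-2-tert-butyl-5-(2,2-dimethoxyethyl)-5-methyl-1,3-dioxolan-4-one | C[C@]1(CC(OC)OC)O[C@H](C(C)(C)C)OC1=O | intermediate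
8 | 2,3-O-isopropylidene-D-erythronolactone, (3aR,6aR)-2,2-dimethyldihydrofuro[3,4-d][1,3]dioxol-4(3aH)-one | CC1(C)O[C@@H]2COC(=O)[C@@H]2O1 | starting material
9 | trimethylsilylacetylene | C#C[Si](C)(C)C | starting material
10 | (3aR,6aR)-2,2-dimethyl-4-[(trimethylsilyl)ethynyl]tetrahydrofuro[3,4-d][1,3]dioxol-4-ol (anomer mixture) | CC1(C)O[C@@H]2COC(O)(C#C[Si](C)(C)C)[C@@H]2O1 | intermediate
11 | {(4R,5S)-2,2-dimethyl-5-[4-(trimethylsilyl)but-1-en-3-yn-2-yl]-1,3-dioxolan-4-yl}methanol | CC1(C)O[C@H](CO)[C@H](C(=C)C#C[Si](C)(C)C)O1 | intermediate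
12 | [(4R,5S)-5-(but-1-en-3-yn-2-yl)-2,2-dimethyl-1,3-dioxolan-4-yl]methanol | CC1(C)O[C@H](CO)[C@H](C(=C)C#C)O1 | intermediate
13 | {[(4R,5S)-5-(but-1-en-3-yn-2-yl)-2,2-dimethyl-1,3-dioxolan-4-yl]methoxy}triethylsilane | CC1(C)O[C@H](CO[Si](CC)(CC)CC)[C@H](C(=C)C#C)O1 | intermediate
14 | (6R)-2-[(4S,5R)-2,2-dimethyl-5-{[(triethylsilyl)oxy]methyl}-1,3-dioxolan-4-yl]-6-hydroxy-8,8-dimethoxy-6-methyloct-1-en-3-yn-5-one | CC1(C)O[C@H](CO[Si](CC)(CC)CC)[C@H](C(=C)C#CC(=O)[C@](C)(O)CC(OC)OC)O1 | intermediate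
15 | (2R)-2-(2,2-dimethoxyethyl)-5-{1-[(4S,5R)-2,2-dimethyl-5-{[(triethylsilyl)oxy]methyl}-1,3-dioxolan-4-yl]ethenyl}-2-methylfuran-3(2H)-one | CC1(C)O[C@H](CO[Si](CC)(CC)CC)[C@H](C(=C)C2=CC(=O)[C@@](C)(CC(OC)OC)O2)O1 | intermediate
16 | (4S,5S)-5-{1-[(5R)-5-(2,2-dimethoxyethyl)-5-methyl-4-oxo-4,5-dihydrofuran-2-yl]ethenyl}-2,2-dimethyl-1,3-dioxolane-4-carbaldehyde | CC1(C)O[C@H](C=O)[C@H](C(=C)C2=CC(=O)[C@@](C)(CC(OC)OC)O2)O1 | intermediate
17 | methyl acrylate | C=CC(=O)OC | starting material
18 | methyl 2-{hydroxy[(4R,5S)-5-{1-[(5R)-5-(2,2-dimethoxyethyl)-5-methyl-4-oxo-4,5-dihydrofuran-2-yl]ethenyl}-2,2-dimethyl-1,3-dioxolan-4-yl]methyl}prop-2-enoate (carbinol epimers) | CC1(C)O[C@H](C(O)C(=C)C(=O)OC)[C@H](C(=C)C2=CC(=O)[C@@](C)(CC(OC)OC)O2)O1 | intermediate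
19 | methyl (2Z)-2-(bromomethyl)-3-[(4R,5S)-5-{1-[(5R)-5-(2,2-dimethoxyethyl)-5-methyl-4-oxo-4,5-dihydrofuran-2-yl]ethenyl}-2,2-dimethyl-1,3-dioxolan-4-yl]prop-2-enoate | CC1(C)O[C@H](/C=C(\CBr)C(=O)OC)[C@H](C(=C)C2=CC(=O)[C@@](C)(CC(OC)OC)O2)O1 | intermediate
20 | methyl (2Z)-2-(bromomethyl)-3-[(4R,5S)-2,2-dimethyl-5-{1-[(5R)-5-methyl-4-oxo-5-(2-oxoethyl)-4,5-dihydrofuran-2-yl]ethenyl}-1,3-dioxolan-4-yl]prop-2-enoate | CC1(C)O[C@H](/C=C(\CBr)C(=O)OC)[C@H](C(=C)C2=CC(=O)[C@@](C)(CC=O)O2)O1 | intermediate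
21 | ring-closed (C7–C8) ten-membered carbocycle of 22 with the lactone open as the C12 methyl ester and C8–OSiMe3, all stereocentres arranged as in 25 | CC1(C)O[C@@H]2[C@@H](C(=C)C(=O)OC)[C@@H](O[Si](C)(C)C)C[C@@]3(C)OC(=CC3=O)C(=C)[C@@H]2O1 | intermediate
22 | (5S,6R,7S,8S,10R)-5,6-O-isopropylidene acetal of the 6-O-demethacryloyl target: furanone-bridged ten-membered carbocycle with C4 exo-methylene and cis-fused 8,12-α-methylene-γ-butyrolactone | CC1(C)O[C@@H]2[C@H]3C(=C)C(=O)O[C@H]3C[C@@]4(C)OC(=CC4=O)C(=C)[C@@H]2O1 | intermediate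
23 | 6-O-demethacryloyl target (5,6-diol, all stereocentres arranged as in 25) | O[C@@H]1[C@H]2C(=C)C(=O)O[C@H]2C[C@@]2(C)OC(=CC2=O)C(=C)[C@@H]1O | intermediate
24 | methacrylic anhydride | C=C(C)C(=O)OC(=O)C(C)=C | starting material
25 | CNP0142847.2, (5S,6R,7S,8S,10R)-5-hydroxy-6-methacryloyloxy furanone-bridged 8,12-germacranolide with C4 and C11 exo-methylenes | C=C(C)C(=O)O[C@@H]1[C@H]2C(=C)C(=O)O[C@H]2C[C@@]2(C)OC(=CC2=O)C(=C)[C@@H]1O | target

## Step count and risks

Total step count: 13. Longest linear sequence: 11 steps (steps 1–3, then 6–13).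

**Step 11 (proposed new step).** The risks are wrong facial selectivity at C7, direct cathodic reduction or vinylogous β-alkoxide loss from the allylchromium, and oligomerisation. Fallback by known allylboration chemistry, setting out from 19 and returning at 22:
- Pd2(dba)3-catalysed borylation of 19 with bis(pinacolato)diboron in DMSO at 50 °C gives methyl (2E)-3-[(4R,5S)-5-{1-[(5R)-5-(2,2-dimethoxyethyl)-5-methyl-4-oxo-4,5-dihydrofuran-2-yl]ethenyl}-2,2-dimethyl-1,3-dioxolan-4-yl]-2-[(4,4,5,5-tetramethyl-1,3,2-dioxaborolan-2-yl)methyl]prop-2-enoate F2.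
- Amberlyst-15 in wet acetone unmasks the aldehyde to give the corresponding 2-oxoethyl allylboronate F3, which is isolable because 2-alkoxycarbonyl allylboronates are sluggish at room temperature.
- Heating F3 at 2 mM in toluene at 80 °C with Sc(OTf)3 (10 mol%) effects intramolecular allylboration through a closed chair transition state (same syn sense), and p-TsOH then lactonises the borate to 22.

**Step 6.** The risks are over-addition or failure of the acetylide at the hindered dioxolanone and incomplete furanone closure. Fallback, setting out from 7 and 12 and returning at 15: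
- 7 is opened with MeNHOMe·HCl and i-PrMgCl in THF to the Weinreb amide (2R)-2-hydroxy-N,4,4-trimethoxy-N,2-dimethylbutanamide F1.
- 12 is silylated separately (Et3SiCl, imidazole) to 13.
- The lithium acetylide of 13 is added to the chloromagnesium alkoxide of F1 to give isolated 14, which is closed to 15 with Ph3PAuNTf2 (2 mol%) in toluene.

**Step 13.** The risk is acylation at C5–OH or a mixture. Fallback, setting out from 23 and returning at 25, which uses that same preference to protect C5 first and so works only if the site preference is the reverse of the one predicted, not if the two hydroxyls are equally reactive: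
- Et3SiOTf and 2,6-lutidine at −78 °C give the 5-O-triethylsilyl ether of diol 23 F4.
- Methacrylic anhydride, Et3N and DMAP acylate the remaining C6–OH to give the 5-O-triethylsilyl ether of 25 F5.
- HF·pyridine in THF at 0 °C removes the silyl group to give 25.

## Further compounds

F1 | step 6 | (2R)-2-hydroxy-N,4,4-trimethoxy-N,2-dimethylbutanamide | CON(C)C(=O)[C@](C)(O)CC(OC)OC
F2 | step 11 | methyl (2E)-3-[(4R,5S)-5-{1-[(5R)-5-(2,2-dimethoxyethyl)-5-methyl-4-oxo-4,5-dihydrofuran-2-yl]ethenyl}-2,2-dimethyl-1,3-dioxolan-4-yl]-2-[(4,4,5,5-tetramethyl-1,3,2-dioxaborolan-2-yl)methyl]prop-2-enoate | CC1(C)O[C@H](/C=C(\CB2OC(C)(C)C(C)(C)O2)C(=O)OC)[C@H](C(=C)C3=CC(=O)[C@@](C)(CC(OC)OC)O3)O1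
F3 | step 11 | methyl (2E)-3-[(4R,5S)-2,2-dimethyl-5-{1-[(5R)-5-methyl-4-oxo-5-(2-oxoethyl)-4,5-dihydrofuran-2-yl]ethenyl}-1,3-dioxolan-4-yl]-2-[(4,4,5,5-tetramethyl-1,3,2-dioxaborolan-2-yl)methyl]prop-2-enoate | CC1(C)O[C@H](/C=C(\CB2OC(C)(C)C(C)(C)O2)C(=O)OC)[C@H](C(=C)C3=CC(=O)[C@@](C)(CC=O)O3)O1
F4 | step 13 | 5-O-triethylsilyl ether of diol 23 (C6–OH free, stereocentres arranged as in 25) | O[C@@H]1[C@H]2C(=C)C(=O)O[C@H]2C[C@@]2(C)OC(=CC2=O)C(=C)[C@@H]1O[Si](CC)(CC)CC
F5 | step 13 | 5-O-triethylsilyl ether of 25 | C=C(C)C(=O)O[C@@H]1[C@H]2C(=C)C(=O)O[C@H]2C[C@@]2(C)OC(=CC2=O)C(=C)[C@@H]1O[Si](CC)(CC)CC
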